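Amounts first: this flask is charged with 0.053 M of electrophile, 0.0583 M of nucleophile and 0.0636 M of solid base, none of it dissolved at the start.

common to all: solid base 0.0636 M

| charge | electrophile | nucleophile | remark | time |
|---|---|---|---|---|
| elm | 0.053 M | 0.029 M | run made earlier |  |
| larch | 0.053 M | 0.12 M | run made earlier |  |
| maple | 0.080 M | 0.0583 M | run made earlier |  |
| flask | 0.053 M | 0.0583 M |  | 30 h |

| run | time / h | target / % | electrophile / % |
|---|---|---|---|
| elm | 8.00 | 25.6 | 71.8 |
| elm | 15.0 | 31.2 | 67.8 |
| elm | 25.0 | 33.8 | 60.6 |
| elm | 30.0 | 38.7 | 58.8 |
| larch | 4.00 | 61.6 | 38.0 |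
| larch | 10.0 | 83.3 | 16.1 |
| larch | 20.0 | 94.0 | 6.1 |
| larch | 30.0 | 96.0 | 1.2 |
| maple | 2.50 | 24.1 | 79.4 |
| maple | 6.00 | 36.1 | 63.4 |
| maple | 12.0 | 40.5 | 59.1 |
| maple | 30.0 | 44.9 | 52.4 |

(scatter of a reading: 1 percentage point)

- what is said of acid set free includes crystals
- crystals, solid base is a solid; its amount is given per volume of the solution
- steps thought possible: electrophile + nucleophile -> acid set free + target; nucleophile + acid set free <-> protonated nucleophile; acid set free + free base <-> salt of the base; crystals <-> acid set free; acid set free + target -> side product; solid base <-> free base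
- at the start none of the solid base is in solution

- concentration of target at 30 h, in M
- concentration of electrophile at 30 h, in M
- concentration of side product at 30 h, in M

*Which concentration governs the rate?* Free nucleophile, as I read the runs. Larch, whose 0.12 M of nucleophile covers its electrophile at two apiece, reads 96.0 % of target at 30.0 h; elm, charged 0.029 M, reads 38.7 %.

*Why two apiece?* I take it that one nucleophile makes the target and a second takes up the acid set free as protonated nucleophile. In this flask that gives 0.0291 M: the stall amount S, half of the nucleophile charged.

*Do the readings show it?* Maple, with S of 0.0291 M, reads 0.0289 M of target at 6.00 h. Elm, with S of 0.0145 M, reads 0.0136 M at 8.00 h. Both then creep.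

*So is S a wall?* No. Elm reads 0.0205 M at 30.0 h, which is 0.00601 M past its S.

*And does this flask get there?* Maple needed 6.00 h, short against 30 h. S also lies below the 0.053 M of electrophile charged to this flask. My own figure for the flask is S plus elm's excess: 0.0352 M of target.

The forecast reasons that “The nucleophile traps the acid set free, so each target consumes about two nucleophiles.” It gives 0.0345 M of target, a little below mine, with 0.0175 M of electrophile and 0.001 M of side product.

The flask gives 0.0340 M of target, 0.0178 M of electrophile and 0.00120 M of side product, the last above the forecast.

    electrophile + nucleophile → acid set free + target (k = 3.10 L mol⁻¹ h⁻¹)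
    nucleophile + acid set free ⇌ protonated nucleophile, settled at all times (K = 880 L mol⁻¹)
    acid set free + free base ⇌ salt of the base, settled at all times (K = 31000 L mol⁻¹)
    crystals ⇌ acid set free, rate k4*(cs4 - [acid set free]) while solid is left; crystals form when [acid set free] > cs4 (solubility = 10.0 mM, k = 14.0 h⁻¹)
    acid set free + target → side product (k = 0.430 L mol⁻¹ h⁻¹)
    solid base ⇌ free base, rate k6*(cs6 - [free base]) while solid is left; crystals form when [free base] > cs6 (solubility = 2.80 mM, k = 0.130 h⁻¹)

The flask's target stands 0.00490 M above S, with 7.6 % of its nucleophile free, less than the 34 % of electrophile left, and 0.0186 M of protonated nucleophile beside 0.0106 M of salt of the base. The neighbouring flask differs by its 0.099 M of nucleophile, so its S is 0.0495 M, still below 0.053 M. That neighbouring flask gives 0.0477 M of target, just under that S, which is 89.9 % of its electrophile, with 0.00433 M of electrophile left.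

The readings were computed from invented constants; the scatter is artificial.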